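**Retrosynthetic overview**
1. Feature: in the dihydropyran (O1, C2, C3, C4, C5, C6), C2 is benzylic to the 4-hydroxy-3-methoxyphenyl ring, para to its free OH. O1 is the enol oxygen of a C6 aldehyde whose C5=C6 bond is conjugated with benzofuran C2′. The O1–C2 bond can therefore be made, broken and remade through a para-quinone methide.
2. Last disconnection, O1–C2: this leads back to the open C6 aldehyde 29, in which only C3 matters. C2 carries an acetate rather than OH, because a free δ-hydroxy aldehyde would rest as its lactol and close through O1–C6. Acid is also avoided, because it would give a benzylic cation that benzofuran C3′ can capture irreversibly.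
3. C5–C2′: Suzuki–Miyaura coupling of 2-bromoalkene 15 with boronate 24, then hydroboration to bring in the C6 oxygen. The aryl ketone thus enters after all enolate and hydride chemistry on the chain.
4. C2–C3: Evans syn aldol of imide 8 with silylated vanillin 10. It fixes C3 absolutely and avoids a configurationally labile β-acetoxy aldehyde and an aryl-metal addition next to an acetate.
5. Ring order: both benzene rings are bought, the furan ring of the benzofuran is closed in step 10, and the dihydropyran is closed last in step 16.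

Key step: step 16

Remark: locants O1 and C2 to C6 are those of the dihydropyran, primed locants those of the benzofuran, doubly primed those of the 4-hydroxy-3-methoxyphenyl ring. The target SMILES reads as (2R,3S), which is the trans isomer.

**Step 1**
Reactants: 1 tert-butyl acetate; 2 2,3-dibromopropene
Product: 4 tert-butyl 4-bromopent-4-enoate, via lithium enolate 3 (not isolated)
Conditions: LiN(iPr)2, THF, −78 °C; then 2, −78 °C → rt
Reagents that add atoms: none
Why: Ester enolate alkylation; only the allylic C–Br of 2 is displaced (SN2 and SN2′ give the same product), the vinylic C–Br is inert, and the tert-butyl ester suppresses Claisen self-condensation.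

**Step 2**
Reactants: 4 tert-butyl 4-bromopent-4-enoate
Product: 5 4-bromopent-4-enoic acid
Conditions: CF3CO2H, CH2Cl2, rt
Reagents that add atoms: none
Why: Acidolysis of a tert-butyl ester by loss of 2-methylpropene, under which a 2-bromoalkene is stable.

**Step 3**
Reactants: 5 4-bromopent-4-enoic acid; 6 (R)-4-benzyl-2-oxazolidinone
Product: 8 (R)-4-benzyl-3-(4-bromopent-4-enoyl)oxazolidin-2-one, via mixed pivalic anhydride 7 (not isolated)
Conditions: tBuCOCl, Et3N, THF, −20 °C; then LiCl, 6, −20 °C → rt
Reagents that add atoms: none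
Why: N-acylation of the oxazolidinone through a mixed anhydride with LiCl activation; the nucleophile attacks the unhindered carbonyl and not the pivaloyl one.

**Step 4**
Reactants: 9 vanillin
Product: 10 3-methoxy-4-(triisopropylsilyloxy)benzaldehyde
Conditions: iPr3SiCl, imidazole, DMF, rt
Reagents that add atoms: chlorotriisopropylsilane, CC(C)[Si](Cl)(C(C)C)C(C)C
Why: Phenol silylation; the bulky, base-resistant silyl group is chosen because its premature loss would later set off the quinone methide too early.

**Step 5**
Reactants: 8 (R)-4-benzyl-3-(4-bromopent-4-enoyl)oxazolidin-2-one; 10 3-methoxy-4-(triisopropylsilyloxy)benzaldehyde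
Product: 13 (R)-4-benzyl-3-[(2R)-4-bromo-2-{(R)-hydroxy[3-methoxy-4-(triisopropylsilyloxy)phenyl]methyl}pent-4-enoyl]oxazolidin-2-one, via Z-boron enolate 11 (not isolated), via boron aldolate 12 (not isolated)
Conditions: Bu2BOTf, Et3N, CH2Cl2, 0 °C; 10, −78 → 0 °C; then pH 7 buffer, MeOH, 30% H2O2, 0 °C
Reagents that add atoms: none
Why: Evans syn aldol; the Z-boron enolate reacts through a Zimmerman–Traxler chair on the face away from the benzyl group, so the (R)-auxiliary sets the α-carbon (ring C3) and the carbinol carbon (ring C2) as the R,R syn pair.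

**Step 6**
Reactants: 13 syn aldol adduct
Product: 14 (1R,2S)-2-(2-bromoprop-2-en-1-yl)-1-[3-methoxy-4-(triisopropylsilyloxy)phenyl]propane-1,3-diol
Conditions: LiBH4, THF, 0 °C
Reagents that add atoms: none
Why: Reductive cleavage of the N-acyl oxazolidinone to the primary alcohol. C3 keeps its geometry (the descriptor changes to S only by priority) and is no longer next to a carbonyl group, so it cannot epimerise afterwards.

**Step 7**
Reactants: 14 diol
Product: 15 (1R,2S)-2-(acetoxymethyl)-4-bromo-1-[3-methoxy-4-(triisopropylsilyloxy)phenyl]pent-4-en-1-yl acetate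
Conditions: Ac2O, pyridine, DMAP (cat.), CH2Cl2, 0 °C → rt
Reagents that add atoms: acetic anhydride, CC(=O)OC(C)=O
Why: Exhaustive DMAP-catalysed acetylation needs no selectivity, since the primary acetate is the one in the target and the benzylic acetate is the leaving group of the key step and blocks lactol formation.

**Step 8**
Reactants: 16 2-bromo-1,4-dimethoxybenzene
Product: 17 1-(4-bromo-2,5-dimethoxyphenyl)ethanone
Conditions: AcCl, AlCl3, CH2Cl2, 0 °C
Reagents that add atoms: acetyl chloride, CC(=O)Cl
Why: Friedel–Crafts acylation at the position para to bromine and ortho to a methoxy group, the site favoured by all three directing groups and by sterics.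

**Step 9**
Reactants: 17 1-(4-bromo-2,5-dimethoxyphenyl)ethanone
Product: 18 1-(4-bromo-2,5-dihydroxyphenyl)ethanone
Conditions: BBr3, CH2Cl2, −78 °C → rt; H2O
Reagents that add atoms: none
Why: Lewis acid cleavage of both aryl methyl ethers, which tolerates the aryl ketone and the aryl bromide.

**Step 10**
Reactants: 18 1-(4-bromo-2,5-dihydroxyphenyl)ethanone; 19 trimethylsilylacetylene
Product: 22 1-(5-hydroxybenzofuran-6-yl)ethanone, via silylalkyne 20 (not isolated), via ethynylphenol 21 (not isolated)
Conditions: PdCl2(PPh3)2 (cat.), CuI (cat.), Et3N, DMF, 60 °C, degassed, sealed; then K2CO3, MeOH, 60 °C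
Reagents that add atoms: none
Why: Sonogashira coupling at the C–Br bond activated by the para acetyl group, then methanolysis of the C–Si bond and 5-endo-dig addition of the ortho phenol oxygen to the terminal alkyne carbon, which the para acetyl group polarises in the right sense.

**Step 11**
Reactants: 22 1-(5-hydroxybenzofuran-6-yl)ethanone
Product: 23 1-[5-(triisopropylsilyloxy)benzofuran-6-yl]ethanone
Conditions: iPr3SiCl, imidazole, DMAP (cat.), DMF, 40 °C
Reagents that add atoms: chlorotriisopropylsilane, CC(C)[Si](Cl)(C(C)C)C(C)C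
Why: Phenol silylation, warmed because the OH is hydrogen-bonded to the acetyl group; the phenol must be masked for the borane and periodinane steps.

**Step 12**
Reactants: 23 1-[5-(triisopropylsilyloxy)benzofuran-6-yl]ethanone
Product: 24 1-[2-(4,4,5,5-tetramethyl-1,3,2-dioxaborolan-2-yl)-5-(triisopropylsilyloxy)benzofuran-6-yl]ethanone
Conditions: [Ir(OMe)(cod)]2 (cat.), 4,4′-di-tert-butyl-2,2′-bipyridine (cat.), B2pin2, THF, 50 °C
Reagents that add atoms: bis(pinacolato)diboron, CC1(C)OB(OC1(C)C)B1OC(C)(C)C(C)(C)O1
Why: Iridium-catalysed C–H borylation favours the C–H next to the furan oxygen; C4′–H and C7′–H each have an ortho substituent, so only C2′ should react, and aryl ketones are tolerated.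

**Step 13**
Reactants: 15 bromoalkene diacetate; 24 benzofuran-2-yl boronate
Product: 25 (1R,2S)-2-(acetoxymethyl)-4-[6-acetyl-5-(triisopropylsilyloxy)benzofuran-2-yl]-1-[3-methoxy-4-(triisopropylsilyloxy)phenyl]pent-4-en-1-yl acetate
Conditions: Pd(dppf)Cl2 (cat.), K3PO4, THF–H2O, 45 °C, degassed
Reagents that add atoms: none
Why: Suzuki–Miyaura coupling of a 2-bromo-1-alkene with a heteroaryl pinacol boronate forms C5–C2′; phosphate base and low temperature are chosen to spare the acetates and the aryl silyl ethers.

**Step 14**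
Reactants: 25 1,1-disubstituted alkene
Product: 27 (1R,2S)-2-(acetoxymethyl)-5-hydroxy-4-[6-(1-hydroxyethyl)-5-(triisopropylsilyloxy)benzofuran-2-yl]-1-[3-methoxy-4-(triisopropylsilyloxy)phenyl]pentyl acetate (epimers at C4 of the chain and at the carbinol carbon), via bis-boron adduct 26 (not isolated)
Conditions: 9-BBN-H (excess), THF, 0 °C → rt; then NaBO3·4H2O, THF–H2O, rt
Reagents that add atoms: sodium perborate, [Na+].[O-]OB=O
Why: Hydroboration–oxidation places boron on the unsubstituted terminus C6 (anti-Markovnikov); the aryl ketone is knowingly reduced as well because step 15 restores it, and the new centres form as mixtures that are erased later.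

**Step 15**
Reactants: 27 diol
Product: 28 (1R,2S)-2-(acetoxymethyl)-4-[6-acetyl-5-(triisopropylsilyloxy)benzofuran-2-yl]-1-[3-methoxy-4-(triisopropylsilyloxy)phenyl]-5-oxopentyl acetate (epimers at C4 of the chain, ring C5)
Conditions: Dess–Martin periodinane, CH2Cl2, 0 °C → rt
Reagents that add atoms: none
Why: Dess–Martin oxidation takes the primary alcohol to the C6 aldehyde and the benzylic secondary alcohol back to the acetyl group in one non-basic operation that leaves acetates, silyl ethers and the enolisable aldehyde intact.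

**Step 16**
Reactants: 28 bis-silylated keto aldehyde diacetate
Product: 31 propolis-benzofuran A, via free bisphenol aldehyde 29 (not isolated), via quinone methide enol 30 (not isolated)
Conditions: CsF, 4 Å MS, degassed DMF (5 mM), 0 → 40 °C; then AcOH
Reagents that add atoms: none
Why: Proposed new method: fluoride strips both aryl silyl ethers to give 29 as its phenoxide, the 4″-phenoxide expels the C2 acetate by 1,6-elimination to the neutral para-quinone methide 30, and the C6 aldehyde, acidified by the benzofuran on C5, reacts as its enolate, whose oxygen adds to methide carbon C2 and restores the arene, so that O1–C2 forms while the C2 and C5 configurations of the precursor are both erased. The closest known reaction types are the intramolecular oxa-1,6-addition of alcohols and phenols to para-quinone methides used for lignan benzylic ethers and the fluoride-triggered release of quinone methides from 4-silyloxybenzyl acetates; an aldehyde enolate oxygen has not been shown as the donor. The dihydropyran closes in a 6-exo-trig mode, since the C2=C1″ bond that is broken lies outside the new ring; only the enolate geometry with O1 cis to C4 can close, and the other geometry feeds it through the aldehyde. C2 is controlled by C3 alone: the product phenoxide can expel the stabilised enolate again, so the closure is reversible and should settle on the half-chair with the aryl group at C2 and the acetoxymethyl group at C3 both pseudo-equatorial, which is trans (2R,3S). The step needs capture by oxygen rather than carbon: attack through C5 would give a cyclobutane with a quaternary carbon, and attack through benzofuran C3′ (an irreversible six-membered carbocycle) costs the furan aromaticity and is held back because the electrophile is a neutral methide and not a benzylic cation. High dilution disfavours intermolecular capture, and the tethered anionic donor keeps the methide short-lived, which protects C3–H from the tautomerisation to a 4-vinylphenol that would erase C3.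

**Compound list**
1 | tert-butyl acetate | CC(=O)OC(C)(C)C | starting material
2 | 2,3-dibromopropene | C=C(Br)CBr | starting material
3 | lithium enolate of tert-butyl acetate | C=C(O[Li])OC(C)(C)C | intermediate
4 | tert-butyl 4-bromopent-4-enoate | C=C(Br)CCC(=O)OC(C)(C)C | intermediate
5 | 4-bromopent-4-enoic acid | C=C(Br)CCC(=O)O | intermediate
6 | (R)-4-benzyl-2-oxazolidinone | O=C1N[C@H](Cc2ccccc2)CO1 | starting material
7 | 4-bromopent-4-enoic pivalic anhydride | C=C(Br)CCC(=O)OC(=O)C(C)(C)C | intermediate
8 | (R)-4-benzyl-3-(4-bromopent-4-enoyl)oxazolidin-2-one | C=C(Br)CCC(=O)N1[C@H](Cc2ccccc2)COC1=O | intermediate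
9 | vanillin | COc1cc(C=O)ccc1O | starting material
10 | 3-methoxy-4-(triisopropylsilyloxy)benzaldehyde | COc1cc(C=O)ccc1O[Si](C(C)C)(C(C)C)C(C)C | intermediate
11 | Z-dibutylboron enolate of 8 | C=C(Br)C/C=C(\OB(CCCC)CCCC)N1[C@H](Cc2ccccc2)COC1=O | intermediate
12 | dibutylboron aldolate of 13 | COc1cc([C@H](OB(CCCC)CCCC)[C@H](C(=O)N2[C@H](Cc3ccccc3)COC2=O)CC(Br)=C)ccc1O[Si](C(C)C)(C(C)C)C(C)C | intermediate
13 | Evans syn aldol adduct (α-carbon R, carbinol carbon R, auxiliary R) | COc1cc([C@H](O)[C@H](C(=O)N2[C@H](Cc3ccccc3)COC2=O)CC(Br)=C)ccc1O[Si](C(C)C)(C(C)C)C(C)C | intermediate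
14 | (1R,2S)-2-(2-bromoprop-2-en-1-yl)-1-[3-methoxy-4-(triisopropylsilyloxy)phenyl]propane-1,3-diol | COc1cc([C@H](O)[C@H](CO)CC(Br)=C)ccc1O[Si](C(C)C)(C(C)C)C(C)C | intermediate
15 | (1R,2S)-2-(acetoxymethyl)-4-bromo-1-[3-methoxy-4-(triisopropylsilyloxy)phenyl]pent-4-en-1-yl acetate | COc1cc([C@H](OC(C)=O)[C@H](COC(C)=O)CC(Br)=C)ccc1O[Si](C(C)C)(C(C)C)C(C)C | intermediate
16 | 2-bromo-1,4-dimethoxybenzene | COc1ccc(OC)c(Br)c1 | starting material
17 | 1-(4-bromo-2,5-dimethoxyphenyl)ethanone | COc1cc(C(C)=O)c(OC)cc1Br | intermediate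
18 | 1-(4-bromo-2,5-dihydroxyphenyl)ethanone | CC(=O)c1cc(O)c(Br)cc1O | intermediate
19 | trimethylsilylacetylene | C#C[Si](C)(C)C | starting material
20 | 1-{2,5-dihydroxy-4-[(trimethylsilyl)ethynyl]phenyl}ethanone | CC(=O)c1cc(O)c(C#C[Si](C)(C)C)cc1O | intermediate
21 | 1-(4-ethynyl-2,5-dihydroxyphenyl)ethanone | CC(=O)c1cc(O)c(C#C)cc1O | intermediate
22 | 1-(5-hydroxybenzofuran-6-yl)ethanone | CC(=O)c1cc2occc2cc1O | intermediate
23 | 1-[5-(triisopropylsilyloxy)benzofuran-6-yl]ethanone | CC(=O)c1cc2occc2cc1O[Si](C(C)C)(C(C)C)C(C)C | intermediate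
24 | 2-pinacolboryl derivative of 23 | CC(=O)c1cc2oc(B3OC(C)(C)C(C)(C)O3)cc2cc1O[Si](C(C)C)(C(C)C)C(C)C | intermediate
25 | Suzuki product, 2-(benzofuran-2-yl)alkene diacetate (1R,2S) | COc1cc([C@H](OC(C)=O)[C@H](COC(C)=O)CC(=C)c2cc3cc(O[Si](C(C)C)(C(C)C)C(C)C)c(C(C)=O)cc3o2)ccc1O[Si](C(C)C)(C(C)C)C(C)C | intermediate
26 | C6 B-alkyl-9-BBN adduct, ketone reduced to its 9-BBN borinate | COc1cc([C@H](OC(C)=O)[C@H](COC(C)=O)CC(CB2C3CCCC2CCC3)c2cc3cc(O[Si](C(C)C)(C(C)C)C(C)C)c(C(C)OB4C5CCCC4CCC5)cc3o2)ccc1O[Si](C(C)C)(C(C)C)C(C)C | intermediate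
27 | C6 primary alcohol with 1-hydroxyethyl group on C6′ (epimer mixture) | COc1cc([C@H](OC(C)=O)[C@H](COC(C)=O)CC(CO)c2cc3cc(O[Si](C(C)C)(C(C)C)C(C)C)c(C(C)O)cc3o2)ccc1O[Si](C(C)C)(C(C)C)C(C)C | intermediate
28 | bis-silylated keto aldehyde diacetate, protected form of the key-step precursor (C5 epimers) | COc1cc([C@H](OC(C)=O)[C@H](COC(C)=O)CC(C=O)c2cc3cc(O[Si](C(C)C)(C(C)C)C(C)C)c(C(C)=O)cc3o2)ccc1O[Si](C(C)C)(C(C)C)C(C)C | intermediate
29 | key-step precursor, (1R,2S)-2-(acetoxymethyl)-4-(6-acetyl-5-hydroxybenzofuran-2-yl)-1-(4-hydroxy-3-methoxyphenyl)-5-oxopentyl acetate (C5 epimers; present as caesium phenoxide) | COc1cc([C@H](OC(C)=O)[C@H](COC(C)=O)CC(C=O)c2cc3cc(O)c(C(C)=O)cc3o2)ccc1O | intermediate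
30 | para-quinone methide carrying the C5=C6 enol (present as enolate; C3 intact) | COC1=CC(=C[C@H](COC(C)=O)CC(=CO)c2cc3cc(O)c(C(C)=O)cc3o2)C=CC1=O | intermediate
31 | propolis-benzofuran A, [(2R,3S)-5-(6-acetyl-5-hydroxybenzofuran-2-yl)-2-(4-hydroxy-3-methoxyphenyl)-3,4-dihydro-2H-pyran-3-yl]methyl acetate | COc1cc([C@@H]2OC=C(c3cc4cc(O)c(C(C)=O)cc4o3)C[C@H]2COC(C)=O)ccc1O | target

**Total step count:** 16
**Longest linear sequence:** 10 steps (1, 2, 3, 5, 6, 7, 13, 14, 15, 16)

**Steps most likely to fail**

1. Step 16 (new method).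
   - What may go wrong: capture of the methide carbon by benzofuran C3′ instead of oxygen; tautomerisation of the methide to the 4-vinylphenol with loss of the C3 configuration; addition of adventitious water; oligomerisation.
   - Fallback principle: known chemistry closes the ring at the other C–O bond, O1–C6, by lactol dehydration and keeps the C2–O bond made in the aldol. The syn aldol has already set C2 as R, which maps onto the trans ring.
   - The fallback sets out from 14. AcCl and 2,4,6-collidine in CH2Cl2 at −78 °C should acetylate only the primary alcohol to give the primary monoacetate F1.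
   - Et3SiOTf and 2,6-lutidine then give the C2 triethylsilyl ether F2.
   - Suzuki–Miyaura coupling with 24 as in step 13 gives the alkene F3.
   - 9-BBN-H followed by NaBO3·4H2O gives the diol F4, and Dess–Martin periodinane gives the keto aldehyde F5.
   - AcOH–THF–H2O removes only the alkyl silyl ether, and the freed δ-hydroxy aldehyde closes to the lactol F6.
   - MsCl and Et3N dehydrate the lactol to the bis-silylated dihydropyran F7.
   - Bu4NF buffered with AcOH removes both aryl silyl groups, and the fallback comes back to the route at 31.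

2. Step 13.
   - What may go wrong: protodeboronation of the 2-benzofuranyl boronate; hydrolysis of the acetates; base-induced loss of the 4″-silyl group, which would set off methide formation early.
   - Fallback principle: the furan ring is built on the chain instead of coupling a finished benzofuran.
   - The fallback sets out from 15. Stille coupling with ethynyltributylstannane (Pd(PPh3)4, toluene, 80 °C, neutral) gives the terminal enyne F8.
   - Sonogashira coupling of F8 with 18 (PdCl2(PPh3)2, CuI, Et3N, DMF, 60 °C) with 5-endo-dig closure in the same flask gives the 5′-phenol F9.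
   - iPr3SiCl and imidazole bring the fallback back to the route at 25.

3. Step 14.
   - What may go wrong: incomplete regiocontrol of boron delivery; slow attack of the borane on the acetates; shift of the silyl group from the 5′-phenol oxygen to the new benzylic alkoxide; ester hydrolysis during the oxidative work-up.
   - Fallback principle: the C6 oxygen is brought in by oxidation, so the ketone is never reduced.
   - The fallback sets out from 25. OsO4 (cat.) and N-methylmorpholine N-oxide in acetone–H2O dihydroxylate the exocyclic alkene to the 1,2-diol F10.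
   - Pyridinium p-toluenesulfonate in toluene ionises the tertiary benzofuran-2-yl carbinol, and a pinacol-type 1,2-hydride shift gives the aldehyde. The fallback comes back to the route at 28, and step 15 is then not needed.

**Further compounds**
F1 | step 16 | (2S,3R)-2-(2-bromoallyl)-3-hydroxy-3-[3-methoxy-4-(triisopropylsilyloxy)phenyl]propyl acetate | COc1cc([C@H](O)[C@H](COC(C)=O)CC(Br)=C)ccc1O[Si](C(C)C)(C(C)C)C(C)C
F2 | step 16 | C2 triethylsilyl ether of F1 | COc1cc([C@H](O[Si](CC)(CC)CC)[C@H](COC(C)=O)CC(Br)=C)ccc1O[Si](C(C)C)(C(C)C)C(C)C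
F3 | step 16 | Suzuki product of F2 with 24 | COc1cc([C@H](O[Si](CC)(CC)CC)[C@H](COC(C)=O)CC(=C)c2cc3cc(O[Si](C(C)C)(C(C)C)C(C)C)c(C(C)=O)cc3o2)ccc1O[Si](C(C)C)(C(C)C)C(C)C
F4 | step 16 | C6 alcohol with 1-hydroxyethyl group from F3 | COc1cc([C@H](O[Si](CC)(CC)CC)[C@H](COC(C)=O)CC(CO)c2cc3cc(O[Si](C(C)C)(C(C)C)C(C)C)c(C(C)O)cc3o2)ccc1O[Si](C(C)C)(C(C)C)C(C)C
F5 | step 16 | keto aldehyde from F4 | COc1cc([C@H](O[Si](CC)(CC)CC)[C@H](COC(C)=O)CC(C=O)c2cc3cc(O[Si](C(C)C)(C(C)C)C(C)C)c(C(C)=O)cc3o2)ccc1O[Si](C(C)C)(C(C)C)C(C)C
F6 | step 16 | (2R,3S)-lactol, 6-hydroxytetrahydropyran (C5 and C6 epimers) | COc1cc([C@@H]2OC(O)C(c3cc4cc(O[Si](C(C)C)(C(C)C)C(C)C)c(C(C)=O)cc4o3)C[C@H]2COC(C)=O)ccc1O[Si](C(C)C)(C(C)C)C(C)C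
F7 | step 16 | bis(triisopropylsilyl) ether of 31 | COc1cc([C@@H]2OC=C(c3cc4cc(O[Si](C(C)C)(C(C)C)C(C)C)c(C(C)=O)cc4o3)C[C@H]2COC(C)=O)ccc1O[Si](C(C)C)(C(C)C)C(C)C
F8 | step 13 | terminal enyne diacetate | COc1cc([C@H](OC(C)=O)[C@H](COC(C)=O)CC(=C)C#C)ccc1O[Si](C(C)C)(C(C)C)C(C)C
F9 | step 13 | 25 with free 5′-OH | COc1cc([C@H](OC(C)=O)[C@H](COC(C)=O)CC(=C)c2cc3cc(O)c(C(C)=O)cc3o2)ccc1O[Si](C(C)C)(C(C)C)C(C)C
F10 | step 14 | C5,C6-diol of 25 (C5 epimers) | COc1cc([C@H](OC(C)=O)[C@H](COC(C)=O)CC(O)(CO)c2cc3cc(O[Si](C(C)C)(C(C)C)C(C)C)c(C(C)=O)cc3o2)ccc1O[Si](C(C)C)(C(C)C)C(C)C
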